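Everything rests on opening ring B (ether carbon 1, C–H 2, C–CH3 3, C–H 4, C–OH 5, C–CO2H 6) between carbons 4 and 5. Carbon 6, whose carboxyl sits between the oxygenated carbons 1 and 5, is then a malonate carbon, carbon 1 a ketone carbon held as its aryl enol ether, and carbons 2–4 a senecioyl unit, so the crowded ether oxygen is attached to a vinyl chloride before ring B exists. The precursor is dienyl malonate 17, carrying the complete ring A with its hydroxyl masked as a methoxymethyl (MOM) ether. In one operation base closes the 4–5 bond, expels methoxide and aromatises ring B to salicylate 19.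

Key step: step 11

Remark: ring A is numbered from the methoxy carbon (position 1 C–OMe, position 2 C–H, position 3 C–CO2H, position 4 C–O–aryl, position 5 C–OH, position 6 C–Cl); the target has no stereocentre and no stereogenic double bond; 14 is drawn as the keto tautomer of what should be a chelated enol.

Step 1
Reactants: 1 2-chlororesorcinol (2-chlorobenzene-1,3-diol)
Product: 3 3-chloro-2,4-dihydroxybenzaldehyde, via aryl iminium chloride 2 (not isolated)
Conditions: POCl3, DMF, MeCN, −15 °C → rt; then H2O, 50 °C
Reagents that add atoms: N,N-dimethylformamide, CN(C)C=O (formyl carbon); water, O (formyl oxygen)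
Why: Vilsmeier–Haack formylation, in which the two activated positions of 1 (each ortho to one hydroxyl and para to the other) are equivalent and the iminium salt 2 is too electron-poor to be attacked a second time before hydrolysis.

Step 2
Reactants: 3 3-chloro-2,4-dihydroxybenzaldehyde
Product: 4 3-chloro-2-hydroxy-4-methoxybenzaldehyde
Conditions: MeI (1.1 equiv), KHCO3, DMF, 30 °C
Reagents that add atoms: iodomethane, CI
Why: Williamson ether synthesis under weak-base control, since the 4-hydroxyl (para to the formyl group, ortho to chlorine) is the more acidic one whereas the 2-hydroxyl is held in a hydrogen bond to the aldehyde, so only the 4-oxygen should be methylated.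

Step 3
Reactants: 4 3-chloro-2-hydroxy-4-methoxybenzaldehyde
Product: 5 3-chloro-4-methoxy-2-(methoxymethoxy)benzaldehyde
Conditions: NaH, THF, 0 °C; MOMCl, 0 °C → rt
Reagents that add atoms: chloromethyl methyl ether, COCCl
Why: Williamson-type O-alkylation, where full deprotonation with NaH breaks the chelate so that the hindered phenoxide is captured by the very reactive chloromethyl ether, and the aldehyde has no α-hydrogen to interfere.

Step 4
Reactants: 5 3-chloro-4-methoxy-2-(methoxymethoxy)benzaldehyde
Product: 7 3-chloro-4-methoxy-2-(methoxymethoxy)phenol, via aryl formate 6 (not isolated)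
Conditions: mCPBA, CH2Cl2, 0 °C → rt; aq. NaHCO3 wash; then K2CO3 (cat.), MeOH, rt
Reagents that add atoms: 3-chloroperoxybenzoic acid, OOC(=O)c1cccc(Cl)c1
Why: Baeyer–Villiger oxidation of the Dakin type, in which the aryl group, made electron-rich by its ortho and para oxygen donors, migrates in preference to hydrogen, followed by mild methanolysis of formate 6, both stages being harmless to the MOM acetal.

Step 5
Reactants: 7 3-chloro-4-methoxy-2-(methoxymethoxy)phenol
Product: 9 4-chloro-2-hydroxy-5-methoxy-3-(methoxymethoxy)benzaldehyde, via salicyl alcohol 8 (not isolated)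
Conditions: MgCl2, Et3N, (CH2O)n, MeCN, 80 °C; aq. citric acid work-up
Reagents that add atoms: formaldehyde (from paraformaldehyde), C=O
Why: Casnati–Skattebøl ortho-formylation, in which the magnesium phenoxide delivers formaldehyde to the only free ortho position (carbon 6 of 7, the future position 3 of ring A) and the salicyl alcohol 8 is oxidised in the flask by hydride transfer to a second formaldehyde, para attack being excluded by the methoxy group.

Step 6
Reactants: 9 4-chloro-2-hydroxy-5-methoxy-3-(methoxymethoxy)benzaldehyde
Product: 10 4-chloro-2-hydroxy-5-methoxy-3-(methoxymethoxy)benzoic acid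
Conditions: NaClO2, NaH2PO4, 2-methylbut-2-ene, t-BuOH/H2O, 0 °C → rt
Reagents that add atoms: sodium chlorite, [Na+].[O-]Cl=O
Why: Pinnick (Lindgren) oxidation, which converts the aldehyde to the acid in a mildly acidic buffer that spares the MOM acetal, while the alkene scavenger removes hypochlorous acid before it can chlorinate the free ring position or oxidise the electron-rich phenol.

Step 7
Reactants: 10 4-chloro-2-hydroxy-5-methoxy-3-(methoxymethoxy)benzoic acid
Product: 11 methyl 4-chloro-2-hydroxy-5-methoxy-3-(methoxymethoxy)benzoate
Conditions: MeI, KHCO3, DMF, rt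
Reagents that add atoms: iodomethane, CI
Why: SN2 alkylation of the carboxylate, because hydrogen carbonate ionises only the carboxylic acid and the salicylate hydroxyl stays protonated and hydrogen-bonded, so the ester should form without O-methylation of the phenol.

Step 8
Reactants: 12 dimethyl malonate (dimethyl propanedioate); 13 3-methylbut-2-enoyl chloride
Product: 14 dimethyl 2-(3-methylbut-2-enoyl)propanedioate
Conditions: NaH (2 equiv), 12 (2 equiv), THF, 0 °C; then 13 (1 equiv), 0 °C → rt; aq. HCl
Reagents that add atoms: none
Why: Claisen-type C-acylation of the sodium enolate of 12, run with two equivalents of enolate because 14 is more acidic than 12, and without a tertiary amine so that 13 is not diverted through a vinylketene that would move the double bond out of conjugation.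

Step 9
Reactants: 14 dimethyl 2-(3-methylbut-2-enoyl)propanedioate
Product: 16 dimethyl 2-(1-chloro-3-methylbut-2-en-1-ylidene)propanedioate, via enol dichlorophosphate 15 (not isolated)
Conditions: POCl3, n-Bu3N, 90 °C; then ice-water
Reagents that add atoms: phosphoryl chloride, O=P(Cl)(Cl)Cl
Why: Deoxychlorination of an enolised acylmalonate, a known route to (1-chloroalkylidene)malonates, in which O-phosphorylation gives 15 and chloride then replaces the dichlorophosphate by addition–elimination at the carbon β to both esters.

Step 10
Reactants: 11 methyl 4-chloro-2-hydroxy-5-methoxy-3-(methoxymethoxy)benzoate; 16 dimethyl 2-(1-chloro-3-methylbut-2-en-1-ylidene)propanedioate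
Product: 17 dimethyl 2-{1-[3-chloro-4-methoxy-6-(methoxycarbonyl)-2-(methoxymethoxy)phenoxy]-3-methylbut-2-en-1-ylidene}propanedioate
Conditions: K2CO3, DMF, rt
Reagents that add atoms: none
Why: Nucleophilic vinylic substitution (addition–elimination), in which the phenoxide of 11 adds to the chlorine-bearing carbon activated by two geminal esters and chloride leaves, so the hindered C–O bond is made on an alkene carbon and not by arylation, with a base too weak to touch the methyl groups.

Step 11
Reactants: 17 dimethyl 2-{1-[3-chloro-4-methoxy-6-(methoxycarbonyl)-2-(methoxymethoxy)phenoxy]-3-methylbut-2-en-1-ylidene}propanedioate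
Product: 19 methyl 4-chloro-2-[3-hydroxy-2-(methoxycarbonyl)-5-methylphenoxy]-5-methoxy-3-(methoxymethoxy)benzoate, via cyclohexadienone 18 (not isolated)
Conditions: LiN(SiMe3)2 (2.2 equiv), THF, −78 °C → rt; then AcOH
Reagents that add atoms: none
Why: LiN(SiMe3)2 removes a proton from a terminal methyl group of 17, the delocalised lithium trienolate adds through its CH2 terminus (the future ring B carbon 4) to the carbonyl carbon of a malonate ester (the future ring B carbon 5), the tetrahedral intermediate loses LiOMe to give cyclohexadienone 18, and 18 is deprotonated at its ring methylene to end as the aromatic lithium phenoxide of 19. The closest known reaction type is the carbanion-induced cyclisation of 2-alkenylidenemalonates to salicylates, a vinylogous Dieckmann condensation that can equally be read as a 6π-electrocyclisation of the trienolate followed by loss of methoxide. Ring B is closed in the 6-exo-trig mode at the ester carbonyl, the bond between ring B carbons 4 and 5 is the only skeletal bond formed, and no stereocentre arises. The step needs deprotonation to win over addition–elimination at the enol ether carbon (ring B carbon 1), which would expel the ring A phenoxide; the bulky, non-nucleophilic amide secures this, and more than two equivalents at −78 °C should turn all of 17 into the non-electrophilic enolate before methoxide is released on warming. Site selectivity is not an issue, because the two malonate esters are identical, both methyl groups lead to the same delocalised anion, whose geometries interconvert and are drained by the irreversible aromatisation, and the ring A ester has no α-hydrogen and could be reached only through an eight-membered ring. All ester groups are methyl, so exchange with the liberated methoxide is invisible, and the MOM acetal is inert to base.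

Step 12
Reactants: 19 methyl 4-chloro-2-[3-hydroxy-2-(methoxycarbonyl)-5-methylphenoxy]-5-methoxy-3-(methoxymethoxy)benzoate
Product: 21 2-(2-carboxy-3-hydroxy-5-methylphenoxy)-4-chloro-3-hydroxy-5-methoxybenzoic acid, via MOM-protected diacid 20 (not isolated)
Conditions: LiOH·H2O (excess), 1,4-dioxane/H2O, 80 °C; then aq. HCl (to about 3 M), 40 °C
Reagents that add atoms: lithium hydroxide monohydrate, [Li+].[OH-].O (one oxygen of each carboxyl group)
Why: Saponification of both methyl esters, run hot because the ring B ester is flanked by two ortho substituents and while the ring A hydroxyl at position 5 is still masked, followed by acid hydrolysis of the MOM acetal of 20 in water without methanol, so that neither carboxyl can be re-esterified.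

Compound list
1 | 2-chlororesorcinol (2-chlorobenzene-1,3-diol) | Oc1cccc(O)c1Cl | starting material
2 | aryl iminium chloride, N-[(3-chloro-2,4-dihydroxyphenyl)methylidene]-N-methylmethanaminium chloride (not isolated) | C[N+](C)=Cc1ccc(O)c(Cl)c1O.[Cl-] | intermediate
3 | 3-chloro-2,4-dihydroxybenzaldehyde | O=Cc1ccc(O)c(Cl)c1O | intermediate
4 | 3-chloro-2-hydroxy-4-methoxybenzaldehyde | COc1ccc(C=O)c(O)c1Cl | intermediate
5 | 3-chloro-4-methoxy-2-(methoxymethoxy)benzaldehyde | COCOc1c(C=O)ccc(OC)c1Cl | intermediate
6 | aryl formate, 3-chloro-4-methoxy-2-(methoxymethoxy)phenyl formate (not isolated) | COCOc1c(OC=O)ccc(OC)c1Cl | intermediate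
7 | 3-chloro-4-methoxy-2-(methoxymethoxy)phenol | COCOc1c(O)ccc(OC)c1Cl | intermediate
8 | salicyl alcohol, 3-chloro-6-(hydroxymethyl)-4-methoxy-2-(methoxymethoxy)phenol (not isolated) | COCOc1c(O)c(CO)cc(OC)c1Cl | intermediate
9 | 4-chloro-2-hydroxy-5-methoxy-3-(methoxymethoxy)benzaldehyde | COCOc1c(O)c(C=O)cc(OC)c1Cl | intermediate
10 | 4-chloro-2-hydroxy-5-methoxy-3-(methoxymethoxy)benzoic acid | COCOc1c(O)c(C(=O)O)cc(OC)c1Cl | intermediate
11 | methyl 4-chloro-2-hydroxy-5-methoxy-3-(methoxymethoxy)benzoate | COCOc1c(O)c(C(=O)OC)cc(OC)c1Cl | intermediate
12 | dimethyl malonate (dimethyl propanedioate) | COC(=O)CC(=O)OC | starting material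
13 | 3-methylbut-2-enoyl chloride | CC(C)=CC(=O)Cl | starting material
14 | dimethyl 2-(3-methylbut-2-enoyl)propanedioate | COC(=O)C(C(=O)OC)C(=O)C=C(C)C | intermediate
15 | enol dichlorophosphate, dimethyl 2-{1-[(dichlorophosphoryl)oxy]-3-methylbut-2-en-1-ylidene}propanedioate (not isolated) | COC(=O)C(C(=O)OC)=C(OP(=O)(Cl)Cl)C=C(C)C | intermediate
16 | dimethyl 2-(1-chloro-3-methylbut-2-en-1-ylidene)propanedioate | COC(=O)C(C(=O)OC)=C(Cl)C=C(C)C | intermediate
17 | dimethyl 2-{1-[3-chloro-4-methoxy-6-(methoxycarbonyl)-2-(methoxymethoxy)phenoxy]-3-methylbut-2-en-1-ylidene}propanedioate | COC(=O)C(C(=O)OC)=C(Oc1c(C(=O)OC)cc(OC)c(Cl)c1OCOC)C=C(C)C | intermediate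
18 | cyclohexadienone, methyl 4-chloro-5-methoxy-2-{[2-(methoxycarbonyl)-5-methyl-3-oxocyclohexa-1,5-dien-1-yl]oxy}-3-(methoxymethoxy)benzoate (not isolated) | COC(=O)C1=C(Oc2c(C(=O)OC)cc(OC)c(Cl)c2OCOC)C=C(C)CC1=O | intermediate
19 | methyl 4-chloro-2-[3-hydroxy-2-(methoxycarbonyl)-5-methylphenoxy]-5-methoxy-3-(methoxymethoxy)benzoate | COC(=O)c1cc(OC)c(Cl)c(OCOC)c1Oc1cc(C)cc(O)c1C(=O)OC | intermediate
20 | MOM-protected diacid, 2-(2-carboxy-3-hydroxy-5-methylphenoxy)-4-chloro-5-methoxy-3-(methoxymethoxy)benzoic acid (not isolated) | COCOc1c(Cl)c(OC)cc(C(=O)O)c1Oc1cc(C)cc(O)c1C(=O)O | intermediate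
21 | 2-(2-carboxy-3-hydroxy-5-methylphenoxy)-4-chloro-3-hydroxy-5-methoxybenzoic acid | COc1cc(C(=O)O)c(Oc2cc(C)cc(O)c2C(=O)O)c(O)c1Cl | target

Total step count: 12 (ring A steps 1–7, acylmalonate branch steps 8–9, union and completion steps 10–12).
Longest linear sequence: 10 steps (steps 1–7, 10, 11, 12).

Steps most likely to fail

Step 11. The amide base or the methoxide set free during the closure may add to the enol ether carbon of the dienyl malonate and expel the ring A phenoxide, or the trienolate may fail to reach the folded geometry and be reprotonated to a deconjugated isomer. The fallback gives up the folding and makes the diaryl ether bond by copper-catalysed Ullmann condensation with a ready-made ring B; it sets out from 11 and comes back to the route at 21. Purchased 3-bromo-5-methylphenol F1 would be converted (NaH, MOMCl, THF) into 1-bromo-3-(methoxymethoxy)-5-methylbenzene F2. Directed ortho-lithiation between the bromine and the acetal oxygen (LiN(i-Pr)2, THF, −78 °C) and trapping with ClCO2Me should give methyl 2-bromo-6-(methoxymethoxy)-4-methylbenzoate F3. Coupling of F3 with 11 (CuI, picolinic acid, K3PO4, DMSO, 90 °C), helped by the ester ortho to bromine, should give methyl 4-chloro-5-methoxy-2-[2-(methoxycarbonyl)-3-(methoxymethoxy)-5-methylphenoxy]-3-(methoxymethoxy)benzoate F4. Under the conditions of step 12, F4 would pass through 2-[2-carboxy-3-(methoxymethoxy)-5-methylphenoxy]-4-chloro-5-methoxy-3-(methoxymethoxy)benzoic acid F5, and the acid stage would remove both acetals to give 21.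

Step 9. Hot POCl3 and the hydrogen chloride it releases may add to or isomerise the diene, or trigger lactonisation of an ester onto the trisubstituted alkene, before the chloride has formed. The fallback replaces deoxychlorination by cold, basic O-sulfonylation; it sets out from 14 and comes back to the route at 17. Treatment of 14 with TsCl, Et3N and catalytic N-methylimidazole in CH2Cl2 at 0 °C should give the enol tosylate dimethyl 2-{3-methyl-1-[(4-methylbenzenesulfonyl)oxy]but-2-en-1-ylidene}propanedioate F6, which would take the place of 16 in the addition–elimination with the phenoxide of 11 (K2CO3, DMF, rt) and deliver 17.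

Step 12. Hydroxide attack at the carbonyl of the ring B ester, shielded by two ortho substituents and deactivated by the neighbouring phenoxide, may stall, and forcing it or prolonging the acid stage may cause protodecarboxylation of the doubly ortho-oxygenated ring B acid. The fallback cleaves the esters at the methyl carbon instead of the carbonyl carbon; it sets out from 19 and comes back to the route at 20. Heating 19 with LiI in pyridine (115 °C) should dealkylate both methyl esters by SN2 attack of iodide, a process insensitive to crowding at the carbonyl, which should leave the aryl methyl ether and the acetal untouched; dilute acid then gives 20, whose acetal is cleaved with aq. HCl at room temperature. This fallback makes no new compound (F0).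

Further compounds
F1 | step 11 | 3-bromo-5-methylphenol (purchased) | Cc1cc(O)cc(Br)c1
F2 | step 11 | 1-bromo-3-(methoxymethoxy)-5-methylbenzene | COCOc1cc(C)cc(Br)c1
F3 | step 11 | methyl 2-bromo-6-(methoxymethoxy)-4-methylbenzoate | COCOc1cc(C)cc(Br)c1C(=O)OC
F4 | step 11 | methyl 4-chloro-5-methoxy-2-[2-(methoxycarbonyl)-3-(methoxymethoxy)-5-methylphenoxy]-3-(methoxymethoxy)benzoate | COC(=O)c1cc(OC)c(Cl)c(OCOC)c1Oc1cc(C)cc(OCOC)c1C(=O)OC
F5 | step 11 | 2-[2-carboxy-3-(methoxymethoxy)-5-methylphenoxy]-4-chloro-5-methoxy-3-(methoxymethoxy)benzoic acid | COCOc1c(Cl)c(OC)cc(C(=O)O)c1Oc1cc(C)cc(OCOC)c1C(=O)O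
F6 | step 9 | dimethyl 2-{3-methyl-1-[(4-methylbenzenesulfonyl)oxy]but-2-en-1-ylidene}propanedioate | COC(=O)C(C(=O)OC)=C(OS(=O)(=O)c1ccc(C)cc1)C=C(C)C
F0 | step 12 | none | none
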